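**Retrosynthetic overview**
- The strategy rests on the free 2'-hydroxyl of ring B, which sits ortho to the C1'–C3 bond, and on the C4 carbonyl next to C3. With the ketone written as an ethylidene, the array O2'–CH(CH3)–C4=C3 of a 4-(1-aryloxyethyl)-2H-chromene is the retron of an aromatic Claisen rearrangement.
- Disconnections: C4=O back to C4=CH–CH3 (glycol cleavage); C1'–C3 back to the O2'–CH(CH3) ether ([3,3] shift with chirality transfer); the ether back to a ring B phenol and an (S)-1-(chromen-4-yl)ethanol (Mitsunobu, inversion).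
- Ring B phenol: from 2,3-dihydroxybenzaldehyde by prenyl ether Claisen (installs the 1,1-dimethylallyl group) and Dakin-type oxidation. Carbinol: from 7-hydroxychroman-4-one by enol triflate, Stille acylation and CBS reduction.
- No ring is built: rings A and C are bought as the chromanone and ring B as the benzaldehyde. They are first joined through the O2' ether, and the key step turns that link into the C1'–C3 bond.

Key step: step 11

Assumption: C3 of the target is (R) as read from the SMILES (CIP order C4 > C2 > C1' > H); MOM ethers protect all phenols because they tolerate the hot neutral, basic, oxidative and reductive steps and leave under mild acid.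

**Route**

Step 1
Reactants: 1 2,3-dihydroxybenzaldehyde; 2 prenyl bromide (1-bromo-3-methylbut-2-ene)
Product: 3 2-hydroxy-3-[(3-methylbut-2-en-1-yl)oxy]benzaldehyde
Conditions: NaH (2.2 equiv), DMSO, rt; then 2 (1.0 equiv), rt
Reagents that add atoms: none
Why: Williamson etherification of the dianion; the 2-phenoxide is conjugated with and chelated to the formyl group, so the 3-phenoxide is the more nucleophilic oxygen and should take the single equivalent of allylic bromide by SN2.

Step 2
Reactants: 3 2-hydroxy-3-[(3-methylbut-2-en-1-yl)oxy]benzaldehyde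
Product: 4 2-(methoxymethoxy)-3-[(3-methylbut-2-en-1-yl)oxy]benzaldehyde
Conditions: MOMCl, i-Pr2NEt, CH2Cl2, 0 °C to rt
Reagents that add atoms: chloromethyl methyl ether (MOMCl), COCCl
Why: Standard MOM ether formation (O-alkylation of the salicylaldehyde hydroxyl), which also blocks that oxygen's carbon as a migration terminus for the next step.

Step 3
Reactants: 4 2-(methoxymethoxy)-3-[(3-methylbut-2-en-1-yl)oxy]benzaldehyde
Product: 7 3-hydroxy-2-(methoxymethoxy)-4-(2-methylbut-3-en-2-yl)benzaldehyde, via ortho-dienone 5 (not isolated), via trimethylsilyl ether 6 (not isolated)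
Conditions: N,O-bis(trimethylsilyl)acetamide (BSA), N,N-diethylaniline, 185 °C, Ar; then K2CO3, MeOH, rt
Reagents that add atoms: none
Why: Aromatic Claisen rearrangement of the prenyl ether to C4, the only unsubstituted ortho carbon, with allylic inversion to the 1,1-dimethylallyl group; silylation of the phenol as it forms should suppress abnormal Claisen and dihydrobenzofuran formation, and methanolysis on work-up frees the phenol.

Step 4
Reactants: 7 3-hydroxy-2-(methoxymethoxy)-4-(2-methylbut-3-en-2-yl)benzaldehyde
Product: 8 3-methoxy-2-(methoxymethoxy)-4-(2-methylbut-3-en-2-yl)benzaldehyde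
Conditions: MeI, K2CO3, DMF, rt
Reagents that add atoms: iodomethane, CI
Why: Williamson O-methylation of the hindered phenol; aldehyde, MOM ether and vinyl group are inert to these conditions.

Step 5
Reactants: 8 3-methoxy-2-(methoxymethoxy)-4-(2-methylbut-3-en-2-yl)benzaldehyde
Product: 10 3-methoxy-2-(methoxymethoxy)-4-(2-methylbut-3-en-2-yl)phenol, via aryl formate 9 (not isolated)
Conditions: 30% aq. H2O2, (PhSe)2 (4 mol %), CH2Cl2, rt; then K2CO3 (cat.), MeOH, rt
Reagents that add atoms: hydrogen peroxide, OO
Why: Dakin-type (Baeyer–Villiger) oxidation in which the benzeneseleninic peracid formed in situ adds to the aldehyde and the electron-rich ortho-alkoxyaryl group migrates to oxygen; the formate is methanolysed in the same flask, and the hindered monosubstituted vinyl group should be epoxidised far more slowly.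

Step 6
Reactants: 11 7-hydroxychroman-4-one
Product: 12 7-(methoxymethoxy)chroman-4-one
Conditions: MOMCl, i-Pr2NEt, CH2Cl2, 0 °C to rt
Reagents that add atoms: chloromethyl methyl ether (MOMCl), COCCl
Why: Standard MOM protection of the acidic para-acylphenol.

Step 7
Reactants: 12 7-(methoxymethoxy)chroman-4-one
Product: 13 7-(methoxymethoxy)-2H-chromen-4-yl trifluoromethanesulfonate
Conditions: KN(SiMe3)2, THF, −78 °C; then PhNTf2, −78 to 0 °C
Reagents that add atoms: N-phenylbis(trifluoromethanesulfonimide), O=S(=O)(N(c1ccccc1)S(=O)(=O)C(F)(F)F)C(F)(F)F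
Why: Enolate O-sulfonylation to the enol triflate; low temperature keeps the chromanone enolate from ring opening by beta-elimination of the aryloxide.

Step 8
Reactants: 13 7-(methoxymethoxy)-2H-chromen-4-yl trifluoromethanesulfonate; 14 tributyl(1-ethoxyvinyl)stannane
Product: 16 1-[7-(methoxymethoxy)-2H-chromen-4-yl]ethanone, via 4-(1-ethoxyvinyl)chromene 15 (not isolated)
Conditions: Pd(PPh3)4 (5 mol %, zerovalent palladium), LiCl, 1,4-dioxane, 90 °C; then 1 M aq. HCl, THF, rt, brief
Reagents that add atoms: water, O
Why: Stille coupling of the vinyl triflate with the alpha-ethoxyvinyl stannane (an acetyl anion equivalent, LiCl assisting transmetalation), then enol ether hydrolysis, which is far faster than cleavage of the aryl MOM ether in cold dilute acid.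

Step 9
Reactants: 16 1-[7-(methoxymethoxy)-2H-chromen-4-yl]ethanone
Product: 17 (S)-1-[7-(methoxymethoxy)-2H-chromen-4-yl]ethanol
Conditions: (R)-2-methyl-CBS-oxazaborolidine (15 mol %), BH3·SMe2, THF, −20 °C; MeOH quench
Reagents that add atoms: none
Why: Corey–Bakshi–Shibata reduction; the ketone binds the catalyst with the branched chromenyl group as the large substituent and methyl as the small one, so the (R)-catalyst should give the (S)-carbinol as it does for aryl methyl ketones, and 1,2-reduction outruns hydroboration of the conjugated alkene.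

Step 10
Reactants: 10 3-methoxy-2-(methoxymethoxy)-4-(2-methylbut-3-en-2-yl)phenol; 17 (S)-1-[7-(methoxymethoxy)-2H-chromen-4-yl]ethanol
Product: 18 4-{(1R)-1-[3-methoxy-2-(methoxymethoxy)-4-(2-methylbut-3-en-2-yl)phenoxy]ethyl}-7-(methoxymethoxy)-2H-chromene
Conditions: PPh3, DIAD, toluene, 0 °C to rt
Reagents that add atoms: none
Why: Mitsunobu etherification; the phenoxide displaces the alkoxyphosphonium group by SN2, inverting the carbinol carbon from (S) to (R).

Step 11
Reactants: 18 4-{(1R)-1-[3-methoxy-2-(methoxymethoxy)-4-(2-methylbut-3-en-2-yl)phenoxy]ethyl}-7-(methoxymethoxy)-2H-chromene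
Product: 21 6-[(3R,4E)-4-ethylidene-7-(methoxymethoxy)chroman-3-yl]-3-methoxy-2-(methoxymethoxy)-4-(2-methylbut-3-en-2-yl)phenol, via ortho-dienone 19 (not isolated), via trimethylsilyl ether 20 (not isolated)
Conditions: BSA (3 equiv), N,N-diethylaniline, 180 °C, sealed tube, Ar; then K2CO3, MeOH, rt
Reagents that add atoms: none
Why: Thermal aromatic Claisen rearrangement, a concerted suprafacial [3,3] shift across C1'=C2'–O–CH(CH3)–C4=C3: the O2'–CH bond breaks as C1' of ring B bonds to C3 of ring C and the alkene moves to the exocyclic C4=CH–CH3 position, after which ortho-dienone 19 enolises and the new 2'-phenol is capped by BSA as 20 (so that it cannot add across the ethylidene) and released by methanolysis. The closest known reaction type is the aromatic Claisen rearrangement of enantioenriched secondary allylic aryl ethers with 1,3-chirality transfer. No ring is closed: rings A, B and C are all present in 18, and only the link between them changes from the O2'–C ether tether to the C1'–C3 bond. C3 is set by transfer of the (R)-carbinol configuration: the carbinol methyl cannot lie beside the peri C5–H of ring A and so sits on the C3 side of the allyl plane, which puts the departing oxygen, and therefore the arriving C1', on the face that gives (3R) together with the (E)-ethylidene. The step needs ortho-regioselective and face-selective delivery; the first is secured because C1' is the only open position ortho to O2' (C3' carries the MOM ether, the para carbon C5' the dimethylallyl group) and the second by the peri interaction, and any (Z)-isomer, which would carry (3S), is removed by chromatography before the alkene is cleaved.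

Step 12
Reactants: 21 6-[(3R,4E)-4-ethylidene-7-(methoxymethoxy)chroman-3-yl]-3-methoxy-2-(methoxymethoxy)-4-(2-methylbut-3-en-2-yl)phenol
Product: 22 (3R,4E)-4-ethylidene-3-[4-methoxy-2,3-bis(methoxymethoxy)-5-(2-methylbut-3-en-2-yl)phenyl]-7-(methoxymethoxy)chroman
Conditions: NaH, MOMCl, THF–DMF, 0 °C to rt
Reagents that add atoms: chloromethyl methyl ether (MOMCl), COCCl
Why: MOM ether formation on the hindered 2'-phenoxide, so that the phenol can neither be oxidised by periodate nor add to C4 later; C3–H is not acidic while C4 is an alkene carbon.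

Step 13
Reactants: 22 (3R,4E)-4-ethylidene-3-[4-methoxy-2,3-bis(methoxymethoxy)-5-(2-methylbut-3-en-2-yl)phenyl]-7-(methoxymethoxy)chroman
Product: 23 (3R,4S)-4-[(1S)-1-hydroxyethyl]-3-[4-methoxy-2,3-bis(methoxymethoxy)-5-(2-methylbut-3-en-2-yl)phenyl]-7-(methoxymethoxy)chroman-4-ol
Conditions: OsO4 (2 mol %), NMO (1.2 equiv), acetone–H2O, 0 °C to rt, stopped when 22 is consumed
Reagents that add atoms: osmium tetroxide (OsO4, catalytic oxygen carrier), O=[Os](=O)(=O)=O; N-methylmorpholine N-oxide, C[N+]1([O-])CCOCC1; water, O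
Why: Upjohn syn-dihydroxylation, expected to prefer the electron-rich trisubstituted styrenyl ethylidene over the monosubstituted vinyl group held on a quaternary carbon, and to occur anti to the C3 aryl group (the two new centres are lost in the next step, so their configuration is immaterial).

Step 14
Reactants: 23 (3R,4S)-4-[(1S)-1-hydroxyethyl]-3-[4-methoxy-2,3-bis(methoxymethoxy)-5-(2-methylbut-3-en-2-yl)phenyl]-7-(methoxymethoxy)chroman-4-ol
Product: 24 (3R)-3-[4-methoxy-2,3-bis(methoxymethoxy)-5-(2-methylbut-3-en-2-yl)phenyl]-7-(methoxymethoxy)chroman-4-one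
Conditions: NaIO4, THF–pH 7 phosphate buffer, 0 °C to rt
Reagents that add atoms: none
Why: Malaprade glycol cleavage unveils the C4 ketone under neutral buffered conditions, so the now enolisable benzylic C3 centre should keep its configuration.

Step 15
Reactants: 24 (3R)-3-[4-methoxy-2,3-bis(methoxymethoxy)-5-(2-methylbut-3-en-2-yl)phenyl]-7-(methoxymethoxy)chroman-4-one
Product: 25 (3R)-3-[2,3-dihydroxy-4-methoxy-5-(2-methylbut-3-en-2-yl)phenyl]-7-hydroxychroman-4-one (CNP0134633.2)
Conditions: HCl (about 1.5 M) in MeOH–THF, 0 °C to rt; pH 7 buffer work-up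
Reagents that add atoms: none
Why: Acid-catalysed acetal exchange transfers the three methoxymethyl groups to methanol; cold dilute acid and a neutral work-up are chosen to avoid enolisation at C3 and cyclodehydration of the 2'-hydroxy ketone.

**Compound list**
1 | 2,3-dihydroxybenzaldehyde | O=Cc1cccc(O)c1O | starting material
2 | prenyl bromide | CC(C)=CCBr | starting material
3 | 2-hydroxy-3-[(3-methylbut-2-en-1-yl)oxy]benzaldehyde | O=Cc1cccc(OCC=C(C)C)c1O | intermediate
4 | 2-(methoxymethoxy)-3-[(3-methylbut-2-en-1-yl)oxy]benzaldehyde | O=Cc1cccc(OCC=C(C)C)c1OCOC | intermediate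
5 | 2-(methoxymethoxy)-4-(2-methylbut-3-en-2-yl)-3-oxocyclohexa-1,5-diene-1-carbaldehyde (racemic ortho-dienone, not isolated) | O=CC1=C(OCOC)C(=O)C(C(C)(C)C=C)C=C1 | intermediate
6 | 2-(methoxymethoxy)-4-(2-methylbut-3-en-2-yl)-3-(trimethylsilyloxy)benzaldehyde (not isolated) | O=Cc1ccc(C(C)(C)C=C)c(O[Si](C)(C)C)c1OCOC | intermediate
7 | 3-hydroxy-2-(methoxymethoxy)-4-(2-methylbut-3-en-2-yl)benzaldehyde | O=Cc1ccc(C(C)(C)C=C)c(O)c1OCOC | intermediate
8 | 3-methoxy-2-(methoxymethoxy)-4-(2-methylbut-3-en-2-yl)benzaldehyde | O=Cc1ccc(C(C)(C)C=C)c(OC)c1OCOC | intermediate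
9 | 3-methoxy-2-(methoxymethoxy)-4-(2-methylbut-3-en-2-yl)phenyl formate (not isolated) | O=COc1ccc(C(C)(C)C=C)c(OC)c1OCOC | intermediate
10 | 3-methoxy-2-(methoxymethoxy)-4-(2-methylbut-3-en-2-yl)phenol | Oc1ccc(C(C)(C)C=C)c(OC)c1OCOC | intermediate
11 | 7-hydroxychroman-4-one | O=C1CCOc2cc(O)ccc12 | starting material
12 | 7-(methoxymethoxy)chroman-4-one | O=C1CCOc2cc(OCOC)ccc12 | intermediate
13 | 7-(methoxymethoxy)-2H-chromen-4-yl trifluoromethanesulfonate | O=S(=O)(OC1=CCOc2cc(OCOC)ccc12)C(F)(F)F | intermediate
14 | tributyl(1-ethoxyvinyl)stannane | C=C(OCC)[Sn](CCCC)(CCCC)CCCC | starting material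
15 | 4-(1-ethoxyvinyl)-7-(methoxymethoxy)-2H-chromene (not isolated) | C=C(OCC)C1=CCOc2cc(OCOC)ccc12 | intermediate
16 | 1-[7-(methoxymethoxy)-2H-chromen-4-yl]ethanone | CC(=O)C1=CCOc2cc(OCOC)ccc12 | intermediate
17 | (S)-1-[7-(methoxymethoxy)-2H-chromen-4-yl]ethanol | C[C@H](O)C1=CCOc2cc(OCOC)ccc12 | intermediate
18 | 4-{(1R)-1-[3-methoxy-2-(methoxymethoxy)-4-(2-methylbut-3-en-2-yl)phenoxy]ethyl}-7-(methoxymethoxy)-2H-chromene | C[C@@H](Oc1ccc(C(C)(C)C=C)c(OC)c1OCOC)C1=CCOc2cc(OCOC)ccc12 | intermediate
19 | (6S)-6-[(3S,4E)-4-ethylidene-7-(methoxymethoxy)chroman-3-yl]-3-methoxy-2-(methoxymethoxy)-4-(2-methylbut-3-en-2-yl)cyclohexa-2,4-dien-1-one (ortho-dienone, C6 as expected from a chair transition state, not isolated) | C=CC(C)(C)C1=C[C@@H]([C@@H]2COc3cc(OCOC)ccc3/C2=C/C)C(=O)C(OCOC)=C1OC | intermediate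
20 | {6-[(3R,4E)-4-ethylidene-7-(methoxymethoxy)chroman-3-yl]-3-methoxy-2-(methoxymethoxy)-4-(2-methylbut-3-en-2-yl)phenoxy}trimethylsilane (not isolated) | C=CC(C)(C)c1cc([C@@H]2COc3cc(OCOC)ccc3/C2=C/C)c(O[Si](C)(C)C)c(OCOC)c1OC | intermediate
21 | 6-[(3R,4E)-4-ethylidene-7-(methoxymethoxy)chroman-3-yl]-3-methoxy-2-(methoxymethoxy)-4-(2-methylbut-3-en-2-yl)phenol | C=CC(C)(C)c1cc([C@@H]2COc3cc(OCOC)ccc3/C2=C/C)c(O)c(OCOC)c1OC | intermediate
22 | (3R,4E)-4-ethylidene-3-[4-methoxy-2,3-bis(methoxymethoxy)-5-(2-methylbut-3-en-2-yl)phenyl]-7-(methoxymethoxy)chroman | C=CC(C)(C)c1cc([C@@H]2COc3cc(OCOC)ccc3/C2=C/C)c(OCOC)c(OCOC)c1OC | intermediate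
23 | (3R,4S)-4-[(1S)-1-hydroxyethyl]-3-[4-methoxy-2,3-bis(methoxymethoxy)-5-(2-methylbut-3-en-2-yl)phenyl]-7-(methoxymethoxy)chroman-4-ol (expected major diastereomer) | C=CC(C)(C)c1cc([C@@H]2COc3cc(OCOC)ccc3[C@]2(O)[C@H](C)O)c(OCOC)c(OCOC)c1OC | intermediate
24 | (3R)-3-[4-methoxy-2,3-bis(methoxymethoxy)-5-(2-methylbut-3-en-2-yl)phenyl]-7-(methoxymethoxy)chroman-4-one | C=CC(C)(C)c1cc([C@@H]2COc3cc(OCOC)ccc3C2=O)c(OCOC)c(OCOC)c1OC | intermediate
25 | (3R)-3-[2,3-dihydroxy-4-methoxy-5-(2-methylbut-3-en-2-yl)phenyl]-7-hydroxychroman-4-one (CNP0134633.2) | C=CC(C)(C)c1cc([C@@H]2COc3cc(O)ccc3C2=O)c(O)c(O)c1OC | target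

**Step count**
Total: 15 steps. Longest linear sequence: 11 steps (steps 1–5, then 10–15, from 2,3-dihydroxybenzaldehyde); the chromene branch (steps 6–9) joins at step 10.

**Steps most likely to fail**

1. Step 11 (Claisen rearrangement).
 - What may go wrong: chirality transfer may be incomplete. The transition state with the carbinol methyl on the ring A side is penalised by the peri hydrogen, but it is free of the contact that the favoured arrangement has with C3' and its MOM ether; it would give the (Z)-ethylidene with (3S). The secondary allylic C–O bond may also ionise thermally with loss of the phenol, and any adventitious acid could move the exocyclic alkene into the C3=C4 position and erase C3.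
 - Fallback: drop the sigmatropic C–C bond formation and set out from phenol 10 and chromanone 12. Bromination of 10 with NBS (MeCN, 0 °C) at the only free position ortho to the hydroxyl should give 6-bromo-3-methoxy-2-(methoxymethoxy)-4-(2-methylbut-3-en-2-yl)phenol F1. MOM protection (MOMCl, i-Pr2NEt) should give 1-bromo-4-methoxy-2,3-bis(methoxymethoxy)-5-(2-methylbut-3-en-2-yl)benzene F2. Palladium-catalysed ketone alpha-arylation of 12 with F2 (Pd2(dba)3, XPhos, NaOt-Bu, toluene, 80 °C) should give the racemic tris-MOM isoflavanone F3. Separation of the enantiomers of F3 on a chiral stationary phase returns to the route at 24.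

2. Step 10 (Mitsunobu etherification).
 - What may go wrong: the activated secondary allylic alcohol may eliminate to a 4-vinylchromene, be captured at C3 in an SN2' sense, or lose configuration through an ion pair, so that the ether is formed in low amount or with eroded enantiopurity.
 - Fallback: form the aryl–oxygen bond instead, with retention at the carbinol carbon, setting out from phenol 10 and ketone 16. Phenol 10 is converted with Tf2O and pyridine into 3-methoxy-2-(methoxymethoxy)-4-(2-methylbut-3-en-2-yl)phenyl trifluoromethanesulfonate F4. Miyaura borylation (PdCl2(dppf), bis(pinacolato)diboron, KOAc, dioxane, 80 °C) should give the pinacol boronate 2-[3-methoxy-2-(methoxymethoxy)-4-(2-methylbut-3-en-2-yl)phenyl]-4,4,5,5-tetramethyl-1,3,2-dioxaborolane F5. Aqueous KHF2 in MeOH should give potassium trifluoro[3-methoxy-2-(methoxymethoxy)-4-(2-methylbut-3-en-2-yl)phenyl]borate F6. Ketone 16 is reduced with (S)-2-methyl-CBS-oxazaborolidine and BH3·SMe2 to (R)-1-[7-(methoxymethoxy)-2H-chromen-4-yl]ethanol F7. Copper-catalysed oxidative etherification of F7 with F6 (Cu(OAc)2·H2O cat., DMAP, 4 Å molecular sieves, O2, CH2Cl2, rt) leaves the carbinol C–O bond untouched and returns to the route at 18.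

3. Step 13 (dihydroxylation).
 - What may go wrong: site selectivity may be poor, with competing or subsequent dihydroxylation of the vinyl group of the 1,1-dimethylallyl unit.
 - Fallback: set out from 22 and replace the steric discrimination of the osmylation by a one-stage cleavage with an electrophilic 1,3-dipole, whose rate follows alkene electron density. Ozone (about 1 equiv, Sudan Red 7B end point) in CH2Cl2 at −78 °C should add to the styrenyl ethylidene and give the spiro ozonide of 22 F8 (1,2,4-trioxolane spanning C4 and the former ethylidene carbon, mixture at the two acetal carbons, not isolated). Reduction with Me2S in the same flask returns to the route at 24, bypassing 23.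

**Further compounds**
F1 | step 11 | 6-bromo-3-methoxy-2-(methoxymethoxy)-4-(2-methylbut-3-en-2-yl)phenol | Oc1c(Br)cc(C(C)(C)C=C)c(OC)c1OCOC
F2 | step 11 | 1-bromo-4-methoxy-2,3-bis(methoxymethoxy)-5-(2-methylbut-3-en-2-yl)benzene | COCOc1c(Br)cc(C(C)(C)C=C)c(OC)c1OCOC
F3 | step 11 | racemic 3-[4-methoxy-2,3-bis(methoxymethoxy)-5-(2-methylbut-3-en-2-yl)phenyl]-7-(methoxymethoxy)chroman-4-one | C=CC(C)(C)c1cc(C2COc3cc(OCOC)ccc3C2=O)c(OCOC)c(OCOC)c1OC
F4 | step 10 | 3-methoxy-2-(methoxymethoxy)-4-(2-methylbut-3-en-2-yl)phenyl trifluoromethanesulfonate | C=CC(C)(C)c1ccc(OS(=O)(=O)C(F)(F)F)c(OCOC)c1OC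
F5 | step 10 | 2-[3-methoxy-2-(methoxymethoxy)-4-(2-methylbut-3-en-2-yl)phenyl]-4,4,5,5-tetramethyl-1,3,2-dioxaborolane | C=CC(C)(C)c1ccc(B2OC(C)(C)C(C)(C)O2)c(OCOC)c1OC
F6 | step 10 | potassium trifluoro[3-methoxy-2-(methoxymethoxy)-4-(2-methylbut-3-en-2-yl)phenyl]borate | C=CC(C)(C)c1ccc([B-](F)(F)F)c(OCOC)c1OC.[K+]
F7 | step 10 | (R)-1-[7-(methoxymethoxy)-2H-chromen-4-yl]ethanol | C[C@@H](O)C1=CCOc2cc(OCOC)ccc12
F8 | step 13 | spiro ozonide of 22 (1,2,4-trioxolane at C4, (3R), mixture at the two acetal carbons) | C=CC(C)(C)c1cc([C@@H]2COc3cc(OCOC)ccc3C24OOC(C)O4)c(OCOC)c(OCOC)c1OC
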